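Watch Q fall.

| setting | blue | ochre | teal | alder | birch | ash |
|---|---|---|---|---|---|---|
| E | 0.30 M | 0.30 M | 0.30 M | 0.30 M | 0.30 M | 0.30 M |
| X | 0.47 equiv | 1 equiv | 0.70 equiv | 0.700 equiv | 0.700 equiv | 0.700 equiv |
| D | 1 equiv | 1 equiv | 1 equiv | 1.00 equiv | 1.00 equiv | 1.00 equiv |
| G | 2 equiv | 2 equiv | 3 equiv | 2.00 equiv | 2.00 equiv | 2.00 equiv |
| temperature | 30 °C | 55 °C | 30 °C | 55 °C | 35 °C | 75 °C |
| remark | run made earlier | run made earlier | run made earlier |  |  |  |
| time |  |  |  | 40 h | 40 h | 40 h |

| run | time / h | Q / % |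
|---|---|---|
| blue | 6.00 | 7.9 |
| blue | 20.0 | 7.1 |
| blue | 40.0 | 3.7 |
| blue | 72.0 | 5.1 |
| blue | 96.0 | 5.6 |
| ochre | 2.00 | 20.8 |
| ochre | 6.00 | 17.4 |
| ochre | 12.0 | 17.1 |
| ochre | 20.0 | 16.6 |
| ochre | 25.0 | 16.7 |
| ochre | 30.0 | 19.3 |
| teal | 8.00 | 11.1 |
| teal | 15.0 | 9.9 |
| teal | 30.0 | 7.3 |
| teal | 48.0 | 6.6 |
| teal | 96.0 | 5.0 |

(readings scatter by 1 percentage point)

- reactions considered so far: E + X -> Q; D + X -> L; Q <-> Z; G + X -> J

1. the best flask by amount of Q, in percent of the E charged; "all alike" if 1.5 percentage points covers them all (alder / birch / ash / all alike)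
2. amount of Q at the end, in percent of the E charged, alder
3. amount of Q at the end, in percent of the E charged, birch
4. amount of Q at the end, in percent of the E charged, ash

In these flasks X makes Q from E, L from D and J from G, while Q turns into Z and back. I read the teal table at 30 °C row by row. Its first row gives Q 11.1 % after 8.00 h, and its last gives 5.0 % after 96.0 h, which I take as the floor. So the excess over the floor is 6.1 percentage points in the first row and 2.3 points in the third, at 30.0 h. An excess that shrinks by equal factors in equal times has a half-life, and these readings give about 15.6 h, with the scatter of the readings in it.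

My yardstick is the count of half-lives, the flask's time divided by this half-life: 2.56 in 40 h. Each one divides the excess by 2, so 17.0 % of it remains. Birch at 35 °C is warmer than teal, so I expect it to keep less of its excess than that. An excess like teal's would leave about 1 point in birch, close to the scatter of one reading. The ochre run at 55 °C shows no steady trend after its first row: 17.4 %, then 16.6 %, then 19.3 %. So I count alder and ash as on their floors by 40 h.

The forecast says 12.2 % for alder, 8 % for birch and 15 % for ash, with ash best, and calls birch “essentially equilibrated by 40 h”.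

The flasks give 12.5 % for alder, 8.43 % for birch and 16.4 % for ash, with ash best.

    E + X → Q (k = 0.540 M⁻¹ h⁻¹, Ea = 84.0 kJ mol⁻¹)
    D + X → L (k = 0.310 M⁻¹ h⁻¹, Ea = 84.0 kJ mol⁻¹)
    Q ⇌ Z (K = 1.20, k = 0.0380 h⁻¹, Ea = 93.0 kJ mol⁻¹, ΔH = −37.0 kJ mol⁻¹)
    G + X → J (k = 0.690 M⁻¹ h⁻¹, Ea = 77.0 kJ mol⁻¹)
    (constants at 35 °C)

Birch is still moving at 40 h: its Q stands 0.65 points above the 7.78 % it reaches after 400 h, less than the scatter of one reading. My 2.56 half-lives were read in teal at 30 °C, and the constants at 35 °C give birch about 4.02, which is more than my count. Birch ends at 8.43 % partly because the path from G + X to J uses X: without that path it gives 21.6 %, and without the path from Q to Z it gives 17.1 %. Alder counts 60.3 half-lives of 0.663 h, so its Q to Z ratio of 2.01 is an equilibrium value, which is thermodynamic control. The neighbour flask, like alder but with 2.80 equiv of X, ends with Q 49.2 % and Z 24.5 %, a ratio of 2.01.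

The data are simulated with constants of no real substance; scatter was added.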